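Each quinone ring is numbered C1 (carbonyl flanking the arylethyl carbon), C2 (OH), C3 (CH3), C4 (carbonyl), C5 (ring junction) and C6 (CH2CH2Ar). The 1,3-related oxygens on C2 and C4 identify a resorcinol of polyketide origin, and C4–C5–C5'–C4' is a succinate whose C5 and C5' also bear the C6 acyl groups. Step 5 adds two dianions of methyl 3-oxopentanoate to this core: Claisen acylation forges C3–C4, aldol condensation C1–C6, and both arenes form in one operation. The precursor is dimethyl 2,3-bis[3-(2-methoxyphenyl)propanoyl]succinate, masked as its bis(methoxymethyl enol ether) so that no acidic C5–H interferes.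

Key step: step 5

**Remarks on the chemistry**

- Assumption: the target carries no stereodescriptor, so the hindered C5–C5' axis is taken as unspecified (racemic if configurationally stable). The route has no stereocentre to control.
- Methyl esters are used throughout, so the methoxide expelled in the Claisen stage matches the ester of the nucleophile and cannot scramble ester groups.
- The C5–C5' bond is made from two separately prepared halves, bromide 5 and enolate 6, in exact 1:1 ratio. No free halogen is then present once the enolate of the product can form, which limits over-oxidation to the alkene.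
- The diacylsuccinate 7 is not offered to the dianion as such. Its doubly activated C5–H would be removed at once, which consumes dianion and turns each β-keto ester into an unreactive enolate. It enters the key step as the bis(MOM enol ether) 9, which has the same skeleton and no C5–H and is unmasked by dilute acid in the same operation.
- The aldol closure is 6-exo-trig at the C6 carbonyl. The C1 enolate is delocalised over the exocyclic ester carbonyl and the ring carbonyl C2, so the closure can be written as 6-(enolexo)-exo-trig or as 6-(enolendo)-exo-trig; both are allowed.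
- C7 is the side-chain CH2 attached to C6.

**Route**

Step 1
Reactants: 1 methyl acetoacetate; 2 2-methoxybenzyl bromide
Product: 4 methyl 5-(2-methoxyphenyl)-3-oxopentanoate, via methyl acetoacetate dianion 3 (not isolated)
Conditions: NaH, THF, 0 °C; n-BuLi, 0 °C; then 2, 0 °C → rt; aq. HCl
Reagents that add atoms: none
Why: Huckin–Weiler dianion alkylation, in which the γ-carbanion is far more nucleophilic than the stabilised α-site and is benzylated selectively; no stereocentre is formed.

Step 2
Reactants: 4 methyl 5-(2-methoxyphenyl)-3-oxopentanoate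
Product: 5 methyl 2-bromo-5-(2-methoxyphenyl)-3-oxopentanoate (racemic, configurationally labile)
Conditions: NBS (1.0 equiv), Mg(ClO4)2 (10 mol %), EtOAc, 0 °C → rt, dark
Reagents that add atoms: N-bromosuccinimide, O=C1CCC(=O)N1Br
Why: Electrophilic α-bromination of a β-keto ester through its magnesium-chelated enol, which reacts only at the doubly activated carbon; NBS releases no HBr, so the bromine should neither migrate to the α'-carbon nor attack the anisole ring, and the labile new centre is consumed in step 3.

Step 3
Reactants: 4 methyl 5-(2-methoxyphenyl)-3-oxopentanoate; 5 methyl 2-bromo-5-(2-methoxyphenyl)-3-oxopentanoate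
Product: 7 dimethyl 2,3-bis[3-(2-methoxyphenyl)propanoyl]succinate (meso/racemic mixture), via sodium enolate 6 (not isolated)
Conditions: 4, NaH (1.0 equiv), THF, 0 °C; enolate solution added to 5 (1.0 equiv), THF, −20 °C → rt; aq. NH4Cl
Reagents that add atoms: none
Why: C-alkylation of a β-keto ester enolate by an α-bromo-β-keto ester, the stepwise form of the classical halogen-mediated enolate dimerisation that gives 2,3-diacylsuccinates; bromine exchange between the partners is degenerate because both share one skeleton, and the two epimerisable centres form unselectively and are erased in step 4.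

Step 4
Reactants: 7 dimethyl 2,3-bis[3-(2-methoxyphenyl)propanoyl]succinate
Product: 9 dimethyl 2,3-bis[1-(methoxymethoxy)-3-(2-methoxyphenyl)propylidene]succinate (E/Z mixture), via disodium bis-enolate 8 (not isolated)
Conditions: NaH (2.2 equiv), THF–DMPU, 0 °C; MOMCl (2.5 equiv), 0 °C → rt
Reagents that add atoms: chloromethyl methyl ether, COCCl
Why: O-alkylation of β-keto ester enolates by the hard oxocarbenium-like electrophile MOMCl, favoured because C-alkylation would build a quaternary centre; the basic medium avoids acid-induced Paal–Knorr furan closure of the 1,4-diketone, and the alkene geometry is irrelevant.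

Step 5
Reactants: 9 dimethyl 2,3-bis[1-(methoxymethoxy)-3-(2-methoxyphenyl)propylidene]succinate; 10 methyl 3-oxopentanoate
Product: 14 dimethyl 4,4',6,6'-tetrahydroxy-2,2'-bis[2-(2-methoxyphenyl)ethyl]-5,5'-dimethyl-[1,1'-biphenyl]-3,3'-dicarboxylate, via methyl 3-oxopentanoate dianion 11 (not isolated), via bis-Claisen adduct 12 (not isolated), via bis(triketo ester) 13 (not isolated)
Conditions: 10 (6 equiv), NaH then n-BuLi, THF, 0 °C; add 9, −78 °C → rt; 1 M aq. HCl, THF–MeOH, 0 °C → rt, phase separation; then Ca(OAc)2, MeOH, rt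
Reagents that add atoms: none
Why: Proposed new method: the γ-carbanion of 11, the hardest and most basic site, should add to each ester carbonyl of 9 and expel methoxide (C3–C4 and C3'–C4') to give 12 as its polyenolate, dilute acid then cleaves the MOM enol ethers to unveil the C6 ketones (13), and under Ca(OAc)2 each doubly activated C1 carbon adds to its C6 ketone, after which loss of water and enolisation of C2=O and C4=O deliver the arenes. The closest known reaction type is the Claisen acylation of β-keto ester dianions by esters, β-keto ester enolates included, followed by aldol aromatisation of the resulting 3,5,7-triketo esters to orsellinate-type resorcylates; untested is its twofold use on a hindered 2,3-diacylsuccinate carrying enol ether masks. Each ring closes 6-exo-trig at the C6 carbonyl, a closure that is 6-(enolexo)-exo-trig when the C1 enolate is drawn through the exocyclic ester carbonyl and 6-(enolendo)-exo-trig when it is drawn through C2, both being allowed. No stereocentre is created, since the C3 and C5 centres of 12 and 13 vanish on aromatisation and the hindered C5–C5' axis forms as a racemate. The step needs site selectivity (γ-carbon to C4, α-carbon to C6) and freedom from proton transfer: the intrinsic reactivity order of the dianion and the fully substituted, hindered enol ether carbon C6 (which disfavours conjugate addition–elimination) secure the first, and the absence of any C5–H in 9 secures the second. Competing aldol modes such as C3 onto C6' (five-membered ring) stay reversible under the mild base, whereas only C1 onto C6 ends irreversibly in an aromatic ring.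

Step 6
Reactants: 14 dimethyl 4,4',6,6'-tetrahydroxy-2,2'-bis[2-(2-methoxyphenyl)ethyl]-5,5'-dimethyl-[1,1'-biphenyl]-3,3'-dicarboxylate
Product: 16 6,6'-bis[2-(2-methoxyphenyl)ethyl]-3,3'-dimethyl-[1,1'-biphenyl]-2,2',4,4'-tetrol, via biphenyl diacid 15 (not isolated)
Conditions: KOH, MeOH–H2O (degassed), reflux, Ar; then aq. HCl, 50 °C
Reagents that add atoms: none
Why: Saponification followed by decarboxylation of a 2,4-dihydroxybenzoic acid, which protonates easily at the ipso carbon C1 (ortho and para to the hydroxyls) and loses CO2, as in the conversion of β-orcinol carboxylates to β-orcinols; the aryl methyl ethers are untouched.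

Step 7
Reactants: 16 6,6'-bis[2-(2-methoxyphenyl)ethyl]-3,3'-dimethyl-[1,1'-biphenyl]-2,2',4,4'-tetrol
Product: 17 4,4'-dihydroxy-2,2'-bis[2-(2-methoxyphenyl)ethyl]-5,5'-dimethyl-[1,1'-bi(cyclohexa-1,4-dien-1-yl)]-3,3',6,6'-tetrone (target CNP0293637.0)
Conditions: (KSO3)2NO (5 equiv), KH2PO4 buffer, H2O–acetone, 0 °C → rt
Reagents that add atoms: potassium nitrosodisulfonate (KSO3)2NO, [O]N(S(=O)(=O)[O-])S(=O)(=O)[O-].[K+].[K+]
Why: Teuber oxidation, in which the C4 phenol gives a phenoxyl radical that captures a second equivalent of the reagent at its only free para carbon C1 and collapses to the 1,4-quinone while the C2 hydroxyl is retained; the anisole rings are inert and no stereocentre is involved.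

**Compound list**

1 | methyl acetoacetate | COC(=O)CC(C)=O | starting material
2 | 2-methoxybenzyl bromide | COc1ccccc1CBr | starting material
3 | methyl acetoacetate dianion (sodium lithium salt) | C=C([O-])C=C([O-])OC.[Li+].[Na+] | intermediate
4 | methyl 5-(2-methoxyphenyl)-3-oxopentanoate | COC(=O)CC(=O)CCc1ccccc1OC | intermediate
5 | methyl 2-bromo-5-(2-methoxyphenyl)-3-oxopentanoate (racemic) | COC(=O)C(Br)C(=O)CCc1ccccc1OC | intermediate
6 | sodium enolate of 4 | COC(=O)C=C([O-])CCc1ccccc1OC.[Na+] | intermediate
7 | dimethyl 2,3-bis[3-(2-methoxyphenyl)propanoyl]succinate (meso/racemic, epimerisable) | COC(=O)C(C(=O)CCc1ccccc1OC)C(C(=O)OC)C(=O)CCc1ccccc1OC | intermediate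
8 | disodium bis-enolate of 7 | COC(=O)C(=C([O-])CCc1ccccc1OC)C(C(=O)OC)=C([O-])CCc1ccccc1OC.[Na+].[Na+] | intermediate
9 | dimethyl 2,3-bis[1-(methoxymethoxy)-3-(2-methoxyphenyl)propylidene]succinate (E/Z mixture) | COCOC(CCc1ccccc1OC)=C(C(=O)OC)C(C(=O)OC)=C(OCOC)CCc1ccccc1OC | intermediate
10 | methyl 3-oxopentanoate | CCC(=O)CC(=O)OC | starting material
11 | methyl 3-oxopentanoate dianion (sodium lithium salt) | CC=C([O-])C=C([O-])OC.[Li+].[Na+] | intermediate
12 | dimethyl 4,9-dimethyl-6,7-bis[1-(methoxymethoxy)-3-(2-methoxyphenyl)propylidene]-3,5,8,10-tetraoxododecanedioate (isomer mixture) | COC(=O)CC(=O)C(C)C(=O)C(=C(OCOC)CCc1ccccc1OC)C(=C(OCOC)CCc1ccccc1OC)C(=O)C(C)C(=O)CC(=O)OC | intermediate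
13 | dimethyl 6,7-bis[3-(2-methoxyphenyl)propanoyl]-4,9-dimethyl-3,5,8,10-tetraoxododecanedioate (isomer and tautomer mixture) | COC(=O)CC(=O)C(C)C(=O)C(C(=O)CCc1ccccc1OC)C(C(=O)CCc1ccccc1OC)C(=O)C(C)C(=O)CC(=O)OC | intermediate
14 | dimethyl 4,4',6,6'-tetrahydroxy-2,2'-bis[2-(2-methoxyphenyl)ethyl]-5,5'-dimethyl-[1,1'-biphenyl]-3,3'-dicarboxylate | COC(=O)c1c(O)c(C)c(O)c(c1CCc1ccccc1OC)-c1c(O)c(C)c(O)c(C(=O)OC)c1CCc1ccccc1OC | intermediate
15 | 4,4',6,6'-tetrahydroxy-2,2'-bis[2-(2-methoxyphenyl)ethyl]-5,5'-dimethyl-[1,1'-biphenyl]-3,3'-dicarboxylic acid | OC(=O)c1c(O)c(C)c(O)c(c1CCc1ccccc1OC)-c1c(O)c(C)c(O)c(C(=O)O)c1CCc1ccccc1OC | intermediate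
16 | 6,6'-bis[2-(2-methoxyphenyl)ethyl]-3,3'-dimethyl-[1,1'-biphenyl]-2,2',4,4'-tetrol | COc1ccccc1CCc1cc(O)c(C)c(O)c1-c1c(O)c(C)c(O)cc1CCc1ccccc1OC | intermediate
17 | 4,4'-dihydroxy-2,2'-bis[2-(2-methoxyphenyl)ethyl]-5,5'-dimethyl-[1,1'-bi(cyclohexa-1,4-dien-1-yl)]-3,3',6,6'-tetrone | COc1ccccc1CCC1=C(C2=C(CCc3ccccc3OC)C(=O)C(O)=C(C)C2=O)C(=O)C(C)=C(O)C1=O | target

**Step count and risk**

Total step count: 7. Longest linear sequence: 7 steps (1 and 2 → 4 → 5 → 7 → 9 → 14 → 16 → 17); keto ester 4 enters again at step 3 and methyl 3-oxopentanoate 10 enters at step 5.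

Steps most likely to fail:

1. Step 5 (key step). Proton transfer from the allylic C7–H2 of the vinylogous esters to the γ-carbanion, slow addition to the hindered, donor-deactivated ester carbonyls, or conjugate addition–elimination at C6 could return 9 or misdirect the first bond. In the acid stage, dehydrative closure of the 1,4- or 1,5-dicarbonyl arrays to furans or pyranones could divert 13. The fallback uses known chemistry only, sets out from 2-methoxybenzyl bromide 2 together with a commercial benzoate, and comes back at 14. Commercial methyl 2,4-dihydroxy-3,6-dimethylbenzoate F1 would be iodinated at its only free ring position (I2, NaHCO3, THF–H2O) to methyl 2,4-dihydroxy-5-iodo-3,6-dimethylbenzoate F2, then benzylated (BnBr, K2CO3, DMF) to methyl 2,4-bis(benzyloxy)-5-iodo-3,6-dimethylbenzoate F3. Ullmann homocoupling (Cu powder, DMF, 150 °C) should give dimethyl 4,4',6,6'-tetrakis(benzyloxy)-2,2',5,5'-tetramethyl-[1,1'-biphenyl]-3,3'-dicarboxylate F4. Lateral lithiation of the two methyl groups ortho to the esters (LiN(i-Pr)2, THF, −78 °C) and alkylation with 2 would install both arylethyl chains, giving dimethyl 4,4',6,6'-tetrakis(benzyloxy)-2,2'-bis[2-(2-methoxyphenyl)ethyl]-5,5'-dimethyl-[1,1'-biphenyl]-3,3'-dicarboxylate F5. Hydrogenolysis (H2, Pd/C, EtOAc–MeOH) then returns 14.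

2. Step 7. The electron-rich rings may be over-oxidised, phenoxyl radicals may couple before the second equivalent of oxidant is captured at C1, or the reaction may stall with one ring still a resorcinol. The fallback sets out from 16 and comes back at 17 by bringing in the C1 oxygen through carbon. Vilsmeier–Haack formylation at the single free position of each ring (POCl3, DMF; aq. NaOAc) should give 4,4',6,6'-tetrahydroxy-2,2'-bis[2-(2-methoxyphenyl)ethyl]-5,5'-dimethyl-[1,1'-biphenyl]-3,3'-dicarbaldehyde F6. Dakin oxidation (H2O2, aq. NaOH, 0 °C, then acid) would convert it to 6,6'-bis[2-(2-methoxyphenyl)ethyl]-3,3'-dimethyl-[1,1'-biphenyl]-2,2',4,4',5,5'-hexol F7. Mild dehydrogenation of this hydroxyquinol (Ag2O, Et2O, rt) gives 17.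

3. Step 6. Acyl substitution may be slow at ester carbonyls shielded by two ortho substituents, and the tetraphenolate may be oxidised by air during prolonged heating in alkali. The fallback sets out from 9 and comes back at 15 by changing the ester so that it is cleaved by acid. The key step would be run with the dianion of tert-butyl 3-oxopentanoate F8 to give di-tert-butyl 4,4',6,6'-tetrahydroxy-2,2'-bis[2-(2-methoxyphenyl)ethyl]-5,5'-dimethyl-[1,1'-biphenyl]-3,3'-dicarboxylate F9. Acidolysis (CF3CO2H, CH2Cl2, rt) then gives diacid 15, which loses CO2 on gentle warming in the same medium to reach 16.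

**Further compounds**

F1 | step 5 | methyl 2,4-dihydroxy-3,6-dimethylbenzoate | COC(=O)c1c(O)c(C)c(O)cc1C
F2 | step 5 | methyl 2,4-dihydroxy-5-iodo-3,6-dimethylbenzoate | COC(=O)c1c(O)c(C)c(O)c(I)c1C
F3 | step 5 | methyl 2,4-bis(benzyloxy)-5-iodo-3,6-dimethylbenzoate | COC(=O)c1c(OCc2ccccc2)c(C)c(OCc2ccccc2)c(I)c1C
F4 | step 5 | dimethyl 4,4',6,6'-tetrakis(benzyloxy)-2,2',5,5'-tetramethyl-[1,1'-biphenyl]-3,3'-dicarboxylate | COC(=O)c1c(OCc2ccccc2)c(C)c(OCc2ccccc2)c(c1C)-c1c(OCc2ccccc2)c(C)c(OCc2ccccc2)c(C(=O)OC)c1C
F5 | step 5 | dimethyl 4,4',6,6'-tetrakis(benzyloxy)-2,2'-bis[2-(2-methoxyphenyl)ethyl]-5,5'-dimethyl-[1,1'-biphenyl]-3,3'-dicarboxylate | COC(=O)c1c(OCc2ccccc2)c(C)c(OCc2ccccc2)c(c1CCc1ccccc1OC)-c1c(OCc2ccccc2)c(C)c(OCc2ccccc2)c(C(=O)OC)c1CCc1ccccc1OC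
F6 | step 7 | 4,4',6,6'-tetrahydroxy-2,2'-bis[2-(2-methoxyphenyl)ethyl]-5,5'-dimethyl-[1,1'-biphenyl]-3,3'-dicarbaldehyde | COc1ccccc1CCc1c(C=O)c(O)c(C)c(O)c1-c1c(O)c(C)c(O)c(C=O)c1CCc1ccccc1OC
F7 | step 7 | 6,6'-bis[2-(2-methoxyphenyl)ethyl]-3,3'-dimethyl-[1,1'-biphenyl]-2,2',4,4',5,5'-hexol | COc1ccccc1CCc1c(O)c(O)c(C)c(O)c1-c1c(O)c(C)c(O)c(O)c1CCc1ccccc1OC
F8 | step 6 | tert-butyl 3-oxopentanoate | CCC(=O)CC(=O)OC(C)(C)C
F9 | step 6 | di-tert-butyl 4,4',6,6'-tetrahydroxy-2,2'-bis[2-(2-methoxyphenyl)ethyl]-5,5'-dimethyl-[1,1'-biphenyl]-3,3'-dicarboxylate | CC(C)(C)OC(=O)c1c(O)c(C)c(O)c(c1CCc1ccccc1OC)-c1c(O)c(C)c(O)c(C(=O)OC(C)(C)C)c1CCc1ccccc1OC
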